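**Convention.** Atom numbers C1–C15 are those of the germacrane skeleton of the target (C1–C10 ring, C11–C13 lactone, C14 on C10, C15 on C4). α is the face of the C3–O–C10 bridge.

## The problem

Target 39 is a germacranolide whose ten-membered carbocycle (C1–C10) is bridged by an oxygen between C3 and C10. C3, C2, C1, C10 and that oxygen form a 2,5-dihydrofuran in which C3 is a tertiary hemiketal. A five-membered α-methylene lactone (C6–O–C12–C11–C7) is trans-fused across C6–C7, and C8 carries a (Z)-2-(acetoxymethyl)but-2-enoate.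

There are five stereocentres (C3, C6, C7, C8, C10). The quaternary C10 is separated from the C6–C7–C8 triad by C9 and by two alkenes, so it cannot direct that triad in an open chain. Once the carbocycle exists, C10 dictates C3, because the bridge can close only on the face of the C10 oxygen. C6 can direct C7 across the lactone, and the ring has to direct C8.

Several groups will not survive rough treatment:
- the α-methylene lactone, a Michael acceptor;
- the doubly allylic hemiketal, which ionises with acid and epimerises at C3 whenever it is not held in the bicycle;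
- the Z C4=C5 alkene, which isomerises when conjugated to a C3 carbonyl;
- the side chain, with angelate-type geometry and an allylic acetate;
- on the way, the γ-hydrogen (C6–H) of any butenolide.

The feature that permits the key step is that C7 is the β-carbon of the lactone carbonyl C12 and C8 is oxygenated. C7–C8 is therefore the bond a C8 acyl radical makes with a C7=C11 butenolide. That addition closes the ring C1–C10 and leaves C8 as a ketone.

## Retrosynthesis

**Ester last (C8–O acyl bond).** Cutting the ester of 39 gives diol 32 and acid 37. The side chain would not survive the enolate, hydride and fluoride steps of the core, so it goes on at the end. In 32 the only competitor of the secondary C8 hydroxyl is the tertiary hemiketal hydroxyl. The forward step must avoid nucleophilic amine catalysts, hence the mixed anhydride 38. Acid 37 is traced through hydroxy acid 36, iodo alcohol 35 and iodo enal 34 to crotonaldehyde 33. The iodine marks the carbon that becomes the carboxyl, so the alkene geometry is fixed at the iodination.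

**Hemiketal as a consequence (C3–O bond to the C10 oxygen).** Diol 32 is opened to hydroxy dienone 31 and taken back one oxidation level to triol 30. A dihydrofuran hemiketal that is not yet held in the bicycle would epimerise at C3 through its open form. In the wrong epimer the C3 hydroxyl lies cis to the C9 arm and could capture an activated C8 acyl group. The bridge is therefore carried through the ring closure as an O–Si–O surrogate at the C3 carbinol level (compounds 14 to 29). This keeps the C4 and C9 arms cis on a ring, locks the cis C1=C2 alkene, and has a stable C3 configuration. The price is one late oxidation, which only the doubly allylic C3 hydroxyl of 30 should undergo, and a C3 stereocentre that has to be set.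

**Methylene and C8 carbinol.** The C11=C13 bond of 29 is cut to Mannich base 27 (via ammonium salt 28) and then to lactone 26. This needs a lactone enolate with every hydroxyl silylated. Silyl ether 26 comes from alcohol 25 and this from ketone 24 by reduction.

**Key cut (C7–C8).** Ketone 24 is opened to selenoester 23. Cutting the lactone C–O bond or a ring bond such as C5–C6 or C9–C10 would leave the ten-membered ring to be closed with no new stereocentre gained. The C7–C8 cut closes the carbocycle and creates C7 next to C6 in one step. Precursor 23 is monocyclic apart from the butenolide, with three non-adjacent stereocentres (C3, C6, C10). The forward reaction must close in the 10-exo mode at C7 faster than hydrogen transfer or decarbonylation, and must enter trans to the C6–C5 bond.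

**Acyl radical precursor.** Selenoester 23 comes from acid 22, and this from primary alcohol 20 via aldehyde 21. C8 is kept at the alcohol level until the organometallic steps are over.

**Butenolide (C6–C7 and C12–O).** Butenolide 20 is the lactone of Z-hydroxy enoate 19, the semi-hydrogenation product of ynoate 18. Ynoate 18 is cut at C6–C7 into enal 16 and methyl propiolate 17, joined by a catalytic asymmetric alkynylation that sets C6. Vinyl addition, acrylation and metathesis would take one step more.

**Functional group changes on the chain.** Enal 16 comes from allylic alcohol 15, and this from the bis-silyl ether 14. Silylene 14 is made from cis-enediol 13, which comes from ynediol 12 by semi-hydrogenation. Ynediol 12 comes from ynone 11 by a reagent-controlled reduction that sets C3.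

**Fragment union (C2–C3).** Ynone 11 is cut into alkyne 7 and Weinreb amide 10. An amide is preferred to an aldehyde at C3: it avoids a Z-enal at this stage and gives the ketone that the reagent-controlled reduction needs.

**Starting materials.** Amide 10 comes through hydroxy amide 9 from 3-methylfuran-2(5H)-one 8, whose ring supplies the Z C4=C5 geometry. Alkyne 7 comes from (R)-citramalic acid 1, which supplies C10. Dioxolanone 2 tells the two carboxyls apart. Alcohol 3, silyl ether 4, lactol 5 and hydroxy aldehyde 6 lead to the homologation that adds C2.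

## Roads not taken

**Alternative 1:** The cut is C5–C6, paid for with a temporary C3–C8 bond in a six-membered ring. KH with 18-crown-6 would trigger an anionic oxy-Cope shift and Me3SiCl would trap the C3 enolate as silyl dienol ether A1.
- Merits: ring expansion avoids the entropic and transannular cost of an end-to-end closure, and the cis C1=C2 alkene comes from the six-membered ring. In certainty of ring formation this road is better than the chosen one.
- Weak points: A1 is far from the target. The lactone carbons are a silyloxyethyl chain that must still be oxidised. The C7=C8 alkene must be turned into the C7–H and C8–O stereocentres on a flexible triene. The Z C4=C5 alkene must be regenerated from the dienol ether.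
- Comparison: the chosen plan sets against the safer ring formation a ring closure that delivers ketone 24 with the lactone, C6, C7 and the C8 oxygen already in place.

**Alternative 2:** The cut is C11–C12 and C12–O. PdCl2 with thiourea under CO would turn a C6 hydroxyl and a C7 ethynyl group on the finished bicycle into the α-methylene lactone of A2.
- Merits: the most sensitive group is made in one step at the very end, with no enolate and no amine elimination. This is shorter and gentler than the silylation, Mannich reaction and elimination of the chosen plan, and the C8 oxygen is already in place.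
- Weak points: the road says nothing on how the ten-membered ring is closed. The bicycle must first be built with an ethynyl group at C7 trans to the C6 hydroxyl. The doubly allylic hemiketal has to pass through a palladium and CO step.
- Comparison: the chosen plan sets against the better end game a key step that closes the carbocycle and sets C7 at once.

**Alternative 3:** The cut is C2–C3. CrCl2 with catalytic NiCl2 would add a C2 alkynyl chromium species to a C3 enal and close the ring as propargylic alcohol A3.
- Merits: this polar closure is chemoselective for the aldehyde and tolerates the lactone. C6, C7, C8 and C10 are all set by acyclic chemistry, so no late ketone reduction of uncertain facial sense is needed. In that respect it is better than the chosen plan.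
- Weak points: the ring formed holds an alkyne and is strained. The alkyne must then be semi-hydrogenated next to an exocyclic methylene. C3 must be oxidised on the sensitive compound. The contiguous C6–C7–C8 triad makes the open chain long to build.
- Comparison: the chosen plan sets against this a precursor, 23, with no adjacent stereocentres and a product, 24, that needs only one reduction and the methylene.

Key step: step 18

**Assumption.** The zinc–(S,S)-ProPhenol catalyst is taken to add the propiolate to the enal face that gives the 4R carbinol 18, as with simple enals; the antipodal ligand serves if a model enal shows the opposite sense.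

## Route

Step 1
Reactants: 1 (R)-citramalic acid
Product: 2 2-[(4R)-2,2,4-trimethyl-5-oxo-1,3-dioxolan-4-yl]acetic acid
Conditions: Me2C(OMe)2, p-TsOH·H2O (cat.), rt
Reagents that add atoms: 2,2-dimethoxypropane, COC(C)(C)OC
Why: Acetalisation of an α-hydroxy acid; the five-membered dioxolanone forms in preference to the six-membered dioxanone, which leaves the C8 carboxyl free and the quaternary centre (C10) untouched.

Step 2
Reactants: 2 dioxolanone acid
Product: 3 (5R)-5-(2-hydroxyethyl)-2,2,5-trimethyl-1,3-dioxolan-4-one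
Conditions: BH3·SMe2, THF, 0 °C to rt; MeOH quench
Reagents that add atoms: none
Why: Borane reduces the free carboxylic acid through its acyloxyborane much faster than the lactone-type ester; a neutral quench avoids translactonisation.

Step 3
Reactants: 3 dioxolanone alcohol
Product: 4 (5R)-5-[2-(tert-butyldimethylsilyloxy)ethyl]-2,2,5-trimethyl-1,3-dioxolan-4-one
Conditions: TBSCl, imidazole, CH2Cl2, 0 °C to rt
Reagents that add atoms: tert-butyldimethylsilyl chloride, CC(C)(C)[Si](C)(C)Cl
Why: Standard silylation of a primary alcohol; it also removes the hydroxyl that could translactonise.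

Step 4
Reactants: 4 silyl ether
Product: 5 (5R)-5-[2-(tert-butyldimethylsilyloxy)ethyl]-2,2,5-trimethyl-1,3-dioxolan-4-ol (both anomers)
Conditions: i-Bu2AlH, CH2Cl2, −78 °C; aqueous potassium sodium tartrate
Reagents that add atoms: none
Why: Partial reduction of a dioxolanone to its lactol; the aluminium hemiacetal is stable at −78 °C, and the new hemiacetal centre is lost in step 5.

Step 5
Reactants: 5 lactol
Product: 7 (3R)-5-(tert-butyldimethylsilyloxy)-3-methylpent-1-yn-3-ol, via hydroxy aldehyde 6 (not isolated)
Conditions: MeC(O)C(N2)P(O)(OMe)2, K2CO3, MeOH, 0 °C to rt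
Reagents that add atoms: dimethyl (1-diazo-2-oxopropyl)phosphonate, CC(=O)C(=[N+]=[N-])P(=O)(OC)OC
Why: Seyferth–Gilbert homologation in the Ohira–Bestmann variant; methanolic carbonate opens the lactol with loss of acetone to aldehyde 6, whose carbonyl carbon becomes C1 while the diazo carbon becomes C2. The quaternary centre has no α-hydrogen and cannot epimerise.

Step 6
Reactants: 8 3-methylfuran-2(5H)-one
Product: 9 (2Z)-4-hydroxy-N-methoxy-N,2-dimethylbut-2-enamide
Conditions: MeNH(OMe)·HCl, Me3Al, CH2Cl2, 0 °C to rt
Reagents that add atoms: N,O-dimethylhydroxylamine hydrochloride, CNOC.Cl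
Why: Weinreb aminolysis of a lactone with an aluminium amide; the Z geometry of C4=C5 is inherited from the ring.

Step 7
Reactants: 9 hydroxy amide
Product: 10 (2Z)-4-(tert-butyldimethylsilyloxy)-N-methoxy-N,2-dimethylbut-2-enamide
Conditions: TBSCl, imidazole, CH2Cl2, 0 °C
Reagents that add atoms: tert-butyldimethylsilyl chloride, CC(C)(C)[Si](C)(C)Cl
Why: Immediate silylation of the primary alcohol stops relactonisation of the Z-hydroxy amide.

Step 8
Reactants: 7 alkyne; 10 Weinreb amide
Product: 11 (2Z,7R)-1,9-bis(tert-butyldimethylsilyloxy)-7-hydroxy-3,7-dimethylnon-2-en-5-yn-4-one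
Conditions: 7, n-BuLi (2 equiv), THF, −78 to −20 °C; then 10, −78 to 0 °C; aq. NH4Cl
Reagents that add atoms: none
Why: Acylation of a lithium acetylide (here the alkoxide–acetylide dianion) by a Weinreb amide; the chelated tetrahedral intermediate prevents over-addition. This forms C2–C3 with the Z alkene and C10 unchanged.

Step 9
Reactants: 11 ynone
Product: 12 (3R,6S,7Z)-1,9-bis(tert-butyldimethylsilyloxy)-3,7-dimethylnon-7-en-4-yne-3,6-diol
Conditions: (S)-2-methyl-CBS-oxazaborolidine, BH3·SMe2, THF, −30 °C; MeOH
Reagents that add atoms: none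
Why: Corey–Bakshi–Shibata reduction; the alkynyl group acts as the small and the α-methylalkenyl group as the large substituent, so the (S)-catalyst should give the 6S carbinol (C3, oxygen on the side of the C10 oxygen). The tertiary hydroxyl only consumes borane.

Step 10
Reactants: 12 ynediol
Product: 13 (3R,4Z,6R,7Z)-1,9-bis(tert-butyldimethylsilyloxy)-3,7-dimethylnona-4,7-diene-3,6-diol
Conditions: H2 (1 atm), Pd/CaCO3 poisoned with Pb(OAc)2, quinoline, EtOAc, rt
Reagents that add atoms: none
Why: Lindlar-type syn semi-hydrogenation gives the cis C1=C2 alkene; the isolated trisubstituted alkene is not reduced.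

Step 11
Reactants: 13 cis-enediol
Product: 14 (4R,7R)-2,2-di-tert-butyl-4-[2-(tert-butyldimethylsilyloxy)ethyl]-7-[(2Z)-4-(tert-butyldimethylsilyloxy)but-2-en-2-yl]-4-methyl-4,7-dihydro-1,3,2-dioxasilepine
Conditions: t-Bu2Si(OTf)2, 2,6-lutidine, CH2Cl2, 0 to 25 °C
Reagents that add atoms: di-tert-butylsilyl bis(trifluoromethanesulfonate), CC(C)(C)[Si](OS(=O)(=O)C(F)(F)F)(OS(=O)(=O)C(F)(F)F)C(C)(C)C
Why: Silylene protection of a cis-ene-1,4-diol as a seven-membered dioxasilepine; the secondary oxygen is silylated first and the silyl triflate then closes onto the tertiary hydroxyl. No stereocentre changes, and the C4 and C9 arms end up cis on the ring.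

Step 12
Reactants: 14 silylene bis-silyl ether
Product: 15 (2Z)-3-[(4R,7R)-2,2-di-tert-butyl-4-(2-hydroxyethyl)-4-methyl-4,7-dihydro-1,3,2-dioxasilepin-7-yl]but-2-en-1-ol
Conditions: CSA (cat.), MeOH/CH2Cl2, 0 °C
Reagents that add atoms: none
Why: Acid-catalysed methanolysis removes the two primary TBS ethers much faster than it attacks the hindered di-tert-butylsilylene.

Step 13
Reactants: 15 diol
Product: 16 (2Z)-3-[(4R,7R)-2,2-di-tert-butyl-4-(2-hydroxyethyl)-4-methyl-4,7-dihydro-1,3,2-dioxasilepin-7-yl]but-2-enal
Conditions: MnO2, CH2Cl2, rt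
Reagents that add atoms: none
Why: MnO2 oxidises only the allylic primary alcohol (C6) and leaves the saturated C8 alcohol; Z allylic alcohols of this type are oxidised with retention of geometry.

Step 14
Reactants: 16 Z-enal; 17 methyl propiolate
Product: 18 methyl (4R,5Z)-6-[(4R,7R)-2,2-di-tert-butyl-4-(2-hydroxyethyl)-4-methyl-4,7-dihydro-1,3,2-dioxasilepin-7-yl]-4-hydroxyhept-5-en-2-ynoate
Conditions: Me2Zn (4 equiv), (S,S)-ProPhenol (20 mol %), Ph3PO, toluene, 4 °C
Reagents that add atoms: none
Why: Zinc–ProPhenol catalysed asymmetric alkynylation of an enal with methyl propiolate forms C6–C7; the ligand sets C6 as the 4R carbinol. One extra equivalent of Me2Zn turns the free C8 hydroxyl into its zinc alkoxide.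

Step 15
Reactants: 18 hydroxy ynoate
Product: 20 (5S)-5-{(1Z)-2-[(4R,7R)-2,2-di-tert-butyl-4-(2-hydroxyethyl)-4-methyl-4,7-dihydro-1,3,2-dioxasilepin-7-yl]prop-1-en-1-yl}furan-2(5H)-one, via Z-hydroxy enoate 19 (not isolated)
Conditions: H2 (1 atm), Pd/CaCO3 poisoned with Pb(OAc)2, quinoline, EtOAc, rt; filter; PPTS (cat.), CH2Cl2, rt
Reagents that add atoms: none
Why: Lindlar-type semi-hydrogenation gives the Z γ-hydroxy enoate 19, which lactonises to the butenolide. The C6–O bond is not broken, so C6 keeps its configuration (S here only through a change of CIP priorities).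

Step 16
Reactants: 20 butenolide alcohol
Product: 22 2-[(4R,7R)-2,2-di-tert-butyl-4-methyl-7-{(1Z)-1-[(2S)-5-oxo-2,5-dihydrofuran-2-yl]prop-1-en-2-yl}-4,7-dihydro-1,3,2-dioxasilepin-4-yl]acetic acid, via aldehyde 21 (not isolated)
Conditions: TEMPO (cat.), PhI(OAc)2, MeCN/aq. phosphate buffer (pH 7), rt
Reagents that add atoms: water, O
Why: Oxoammonium oxidation of a primary alcohol to the aldehyde, whose hydrate is oxidised on to the acid; the medium is close to neutral, so the butenolide γ-hydrogen at C6 is not endangered.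

Step 17
Reactants: 22 acid
Product: 23 Se-phenyl 2-[(4R,7R)-2,2-di-tert-butyl-4-methyl-7-{(1Z)-1-[(2S)-5-oxo-2,5-dihydrofuran-2-yl]prop-1-en-2-yl}-4,7-dihydro-1,3,2-dioxasilepin-4-yl]ethaneselenoate
Conditions: (PhSe)2, n-Bu3P (added last), CH2Cl2, 0 °C to rt
Reagents that add atoms: diphenyl diselenide, c1ccc(cc1)[Se][Se]c1ccccc1
Why: Phosphine–diselenide activation; the acyloxyphosphonium ion is captured by selenolate to give the phenyl selenoester without added base.

Step 18
Reactants: 23 selenoester
Product: 24 (3R,6R,7S,10R)-3α,10α-(di-tert-butylsilanediyldioxy)-8-oxo-13-norgermacra-1(2)Z,4Z-dien-6α,12-olide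
Conditions: n-Bu3SnH (1.3 equiv) and AIBN (0.2 equiv) by syringe pump over 10 h, benzene, 80 °C, 2 mM
Reagents that add atoms: none
Why: Bu3Sn• abstracts the phenylseleno group (homolytic substitution at selenium) and leaves the C8 acyl radical, a nucleophilic σ-radical that adds to C7, the electron-poor β-carbon of the butenolide, to form C7–C8; the C11 radical next to the lactone carbonyl then takes hydrogen from n-Bu3SnH and carries the chain. The closest known reaction type is the n-Bu3SnH/AIBN macrocyclisation of acyl radicals from phenyl selenoesters onto enoates and enones, together with the intermolecular addition of acyl radicals to γ-substituted butenolides anti to the γ-substituent. The ring closed is the ten-membered carbocycle C1–C10, in the 10-exo-trig mode: C7 is the alkene carbon that carries the tether and the radical ends on C11 outside the new ring. The new stereocentre C7 is controlled by C6: the tether leaves C6 on one face of the flat butenolide and, held short by the Z C4=C5 alkene and the dioxasilepine with its two arms cis, reaches C7 with C5 and C8 staggered anti about C6–C7, which puts the new bond trans to C6–C5, whereas the cis approach would eclipse these bonds. C7 stays α to the C8 ketone, so a kinetic cis product could be equilibrated to the trans-fused lactone. The step needs attack at C7 in preference to the unactivated C4=C5 alkene, to hydrogen transfer and to decarbonylation: radical polarity favours the butenolide, C4=C5 is reachable only by 7-exo attack on a fully substituted carbon or by 8-endo attack, slow addition of the stannane at high dilution keeps reduction to aldehyde 21 slow, and loss of CO would give only a primary radical. The silylene ring also prevents stannyl-radical isomerisation of the cis C1=C2 alkene.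

Step 19
Reactants: 24 ketone
Product: 25 (3R,6R,7R,8R,10R)-3α,10α-(di-tert-butylsilanediyldioxy)-8β-hydroxy-13-norgermacra-1(2)Z,4Z-dien-6α,12-olide
Conditions: NaBH4, CeCl3·7H2O, MeOH/THF, −78 °C
Reagents that add atoms: none
Why: Luche-type reduction is fast and non-basic, so C7, α to the ketone, is not epimerised. Hydride should enter from the α face of C8, which carries only H-7 and the C10 oxygen, while the β face is screened by C11 and the C14 methyl; this facial sense, giving the 8β (8R) alcohol, is to be confirmed.

Step 20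
Reactants: 25 alcohol
Product: 26 3α,10α-(di-tert-butylsilanediyldioxy)-8β-(triethylsilyloxy)-13-norgermacra-1(2)Z,4Z-dien-6α,12-olide
Conditions: Et3SiOTf, 2,6-lutidine, CH2Cl2, −78 °C
Reagents that add atoms: triethylsilyl trifluoromethanesulfonate, CC[Si](CC)(CC)OS(=O)(=O)C(F)(F)F
Why: Silylation of a hindered secondary alcohol with a silyl triflate; a free 8-alkoxide next to the lactone would invite translactonisation in step 21.

Step 21
Reactants: 26 lactone
Product: 27 13-(dimethylamino)-3α,10α-(di-tert-butylsilanediyldioxy)-8β-(triethylsilyloxy)germacra-1(2)Z,4Z-dien-6α,12-olide (C11 epimers)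
Conditions: LiN(i-Pr)2, THF, −78 °C; Me2N=CH2 iodide, −78 to 0 °C
Reagents that add atoms: N,N-dimethylmethyleneiminium iodide, C[N+](C)=C.[I-]
Why: Mannich reaction of the lactone lithium enolate with Eschenmoser's salt; C11 is the only enolisable position, and its configuration is irrelevant because it becomes sp2 in step 22.

Step 22
Reactants: 27 Mannich base
Product: 29 3α,10α-(di-tert-butylsilanediyldioxy)-8β-(triethylsilyloxy)germacra-1(2)Z,4Z,11(13)-trien-6α,12-olide, via ammonium iodide 28 (not isolated)
Conditions: MeI, MeOH, rt; then NaHCO3 (aq.), EtOAc, rt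
Reagents that add atoms: none
Why: Quaternisation and E1cB elimination of trimethylamine give the exocyclic C11=C13 alkene, the usual way to α-methylene lactones.

Step 23
Reactants: 29 silylated methylene lactone
Product: 30 3α,8β,10α-trihydroxygermacra-1(2)Z,4Z,11(13)-trien-6α,12-olide
Conditions: HF·pyridine, pyridine, THF, 0 to 25 °C
Reagents that add atoms: none
Why: Fluoride cleaves the silylene and the triethylsilyl ether; the buffered acidic medium is tolerated by the α-methylene lactone, unlike basic fluoride sources.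

Step 24
Reactants: 30 triol
Product: 32 (3R,6R,7R,8R,10R)-3β,8β-dihydroxy-3α,10α-epoxygermacra-1,4Z,11(13)-trien-6α,12-olide, via hydroxy dienone 31 (not isolated)
Conditions: MnO2, CH2Cl2, rt
Reagents that add atoms: none
Why: MnO2 oxidises only the doubly allylic C3 hydroxyl; the cis γ-hydroxy enone 31 then closes to the five-membered hemiketal. The bridge can form only on the face of the C10 oxygen, so C10 sets C3 (3R).

Step 25
Reactants: 33 (E)-but-2-enal
Product: 34 (2Z)-2-iodobut-2-enal
Conditions: I2, K2CO3, DMAP (cat.), THF/H2O, rt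
Reagents that add atoms: iodine, [I][I]
Why: α-Iodination of an enal by amine conjugate addition, iodination and elimination; the product keeps the methyl group trans to the formyl group, hence cis to iodine.

Step 26
Reactants: 34 iodo enal
Product: 35 (2Z)-2-iodobut-2-en-1-ol
Conditions: NaBH4, MeOH, 0 °C
Reagents that add atoms: none
Why: 1,2-Reduction of the aldehyde; alkene and vinyl iodide are untouched.

Step 27
Reactants: 35 iodo alcohol
Product: 36 (2Z)-2-(hydroxymethyl)but-2-enoic acid
Conditions: n-BuLi (1 equiv), then t-BuLi (2 equiv), Et2O, −78 °C; CO2; aq. HCl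
Reagents that add atoms: carbon dioxide, O=C=O
Why: Iodine–lithium exchange on the lithium alkoxide proceeds with retention of alkene geometry; carboxylation of the vinyllithium places the carboxyl cis to the C-methyl group (angelate-type geometry).

Step 28
Reactants: 36 hydroxy acid
Product: 37 (2Z)-2-(acetoxymethyl)but-2-enoic acid
Conditions: Ac2O, pyridine, CH2Cl2, 0 °C; aqueous work-up
Reagents that add atoms: acetic anhydride, CC(=O)OC(C)=O
Why: O-Acetylation of the primary alcohol; any mixed anhydride at the carboxyl is hydrolysed on work-up.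

Step 29
Reactants: 32 hemiketal diol; 37 acid
Product: 39 (3R,6R,7R,8R,10R)-8β-[(2Z)-2-(acetoxymethyl)but-2-enoyloxy]-3β-hydroxy-3α,10α-epoxygermacra-1,4Z,11(13)-trien-6α,12-olide, via mixed anhydride 38 (not isolated)
Conditions: 37, 2,4,6-Cl3C6H2COCl, Et3N, toluene, 25 °C; then 32, toluene, 70 °C
Reagents that add atoms: none
Why: Yamaguchi esterification run without a nucleophilic amine catalyst, the variant used for angelates to keep the Z geometry and here also the allylic acetate. The secondary C8 hydroxyl is acylated in preference to the tertiary hemiketal hydroxyl.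

## Compound list

1 | (R)-citramalic acid | C[C@@](O)(CC(=O)O)C(=O)O | starting material
2 | 2-[(4R)-2,2,4-trimethyl-5-oxo-1,3-dioxolan-4-yl]acetic acid | C[C@@]1(CC(=O)O)C(=O)OC(C)(C)O1 | intermediate
3 | (5R)-5-(2-hydroxyethyl)-2,2,5-trimethyl-1,3-dioxolan-4-one | C[C@@]1(CCO)C(=O)OC(C)(C)O1 | intermediate
4 | (5R)-5-[2-(tert-butyldimethylsilyloxy)ethyl]-2,2,5-trimethyl-1,3-dioxolan-4-one | C[C@@]1(CCO[Si](C)(C)C(C)(C)C)C(=O)OC(C)(C)O1 | intermediate
5 | (5R)-5-[2-(tert-butyldimethylsilyloxy)ethyl]-2,2,5-trimethyl-1,3-dioxolan-4-ol (anomers) | C[C@@]1(CCO[Si](C)(C)C(C)(C)C)C(O)OC(C)(C)O1 | intermediate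
6 | (2R)-4-(tert-butyldimethylsilyloxy)-2-hydroxy-2-methylbutanal | C[C@@](O)(CCO[Si](C)(C)C(C)(C)C)C=O | intermediate
7 | (3R)-5-(tert-butyldimethylsilyloxy)-3-methylpent-1-yn-3-ol | C#C[C@@](C)(CCO[Si](C)(C)C(C)(C)C)O | intermediate
8 | 3-methylfuran-2(5H)-one | CC1=CCOC1=O | starting material
9 | (2Z)-4-hydroxy-N-methoxy-N,2-dimethylbut-2-enamide | CON(C)C(=O)/C(C)=C\CO | intermediate
10 | (2Z)-4-(tert-butyldimethylsilyloxy)-N-methoxy-N,2-dimethylbut-2-enamide | CON(C)C(=O)/C(C)=C\CO[Si](C)(C)C(C)(C)C | intermediate
11 | (2Z,7R)-1,9-bis(tert-butyldimethylsilyloxy)-7-hydroxy-3,7-dimethylnon-2-en-5-yn-4-one | CC(C)(C)[Si](C)(C)OC/C=C(/C)C(=O)C#C[C@@](C)(CCO[Si](C)(C)C(C)(C)C)O | intermediate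
12 | (3R,6S,7Z)-1,9-bis(tert-butyldimethylsilyloxy)-3,7-dimethylnon-7-en-4-yne-3,6-diol | CC(C)(C)[Si](C)(C)OC/C=C(/C)[C@H](O)C#C[C@@](C)(CCO[Si](C)(C)C(C)(C)C)O | intermediate
13 | (3R,4Z,6R,7Z)-1,9-bis(tert-butyldimethylsilyloxy)-3,7-dimethylnona-4,7-diene-3,6-diol | CC(C)(C)[Si](C)(C)OC/C=C(/C)[C@H](O)/C=C\[C@@](C)(CCO[Si](C)(C)C(C)(C)C)O | intermediate
14 | (4R,7R)-2,2-di-tert-butyl-4-[2-(tert-butyldimethylsilyloxy)ethyl]-7-[(2Z)-4-(tert-butyldimethylsilyloxy)but-2-en-2-yl]-4-methyl-4,7-dihydro-1,3,2-dioxasilepine | CC(C)(C)[Si](C)(C)OC/C=C(/C)[C@H]1C=C[C@@](C)(CCO[Si](C)(C)C(C)(C)C)O[Si](C(C)(C)C)(C(C)(C)C)O1 | intermediate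
15 | (2Z)-3-[(4R,7R)-2,2-di-tert-butyl-4-(2-hydroxyethyl)-4-methyl-4,7-dihydro-1,3,2-dioxasilepin-7-yl]but-2-en-1-ol | OC/C=C(/C)[C@H]1C=C[C@@](C)(CCO)O[Si](C(C)(C)C)(C(C)(C)C)O1 | intermediate
16 | (2Z)-3-[(4R,7R)-2,2-di-tert-butyl-4-(2-hydroxyethyl)-4-methyl-4,7-dihydro-1,3,2-dioxasilepin-7-yl]but-2-enal | O=C/C=C(/C)[C@H]1C=C[C@@](C)(CCO)O[Si](C(C)(C)C)(C(C)(C)C)O1 | intermediate
17 | methyl propiolate | C#CC(=O)OC | starting material
18 | methyl (4R,5Z)-6-[(4R,7R)-2,2-di-tert-butyl-4-(2-hydroxyethyl)-4-methyl-4,7-dihydro-1,3,2-dioxasilepin-7-yl]-4-hydroxyhept-5-en-2-ynoate | COC(=O)C#C[C@H](O)/C=C(/C)[C@H]1C=C[C@@](C)(CCO)O[Si](C(C)(C)C)(C(C)(C)C)O1 | intermediate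
19 | methyl (2Z,4S,5Z)-6-[(4R,7R)-2,2-di-tert-butyl-4-(2-hydroxyethyl)-4-methyl-4,7-dihydro-1,3,2-dioxasilepin-7-yl]-4-hydroxyhepta-2,5-dienoate | COC(=O)/C=C\[C@H](O)/C=C(/C)[C@H]1C=C[C@@](C)(CCO)O[Si](C(C)(C)C)(C(C)(C)C)O1 | intermediate
20 | (5S)-5-{(1Z)-2-[(4R,7R)-2,2-di-tert-butyl-4-(2-hydroxyethyl)-4-methyl-4,7-dihydro-1,3,2-dioxasilepin-7-yl]prop-1-en-1-yl}furan-2(5H)-one | O=C1C=C[C@@H](/C=C(/C)[C@H]2C=C[C@@](C)(CCO)O[Si](C(C)(C)C)(C(C)(C)C)O2)O1 | intermediate
21 | 2-[(4R,7R)-2,2-di-tert-butyl-4-methyl-7-{(1Z)-1-[(2S)-5-oxo-2,5-dihydrofuran-2-yl]prop-1-en-2-yl}-4,7-dihydro-1,3,2-dioxasilepin-4-yl]acetaldehyde | O=C1C=C[C@@H](/C=C(/C)[C@H]2C=C[C@@](C)(CC=O)O[Si](C(C)(C)C)(C(C)(C)C)O2)O1 | intermediate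
22 | 2-[(4R,7R)-2,2-di-tert-butyl-4-methyl-7-{(1Z)-1-[(2S)-5-oxo-2,5-dihydrofuran-2-yl]prop-1-en-2-yl}-4,7-dihydro-1,3,2-dioxasilepin-4-yl]acetic acid | O=C1C=C[C@@H](/C=C(/C)[C@H]2C=C[C@@](C)(CC(=O)O)O[Si](C(C)(C)C)(C(C)(C)C)O2)O1 | intermediate
23 | Se-phenyl 2-[(4R,7R)-2,2-di-tert-butyl-4-methyl-7-{(1Z)-1-[(2S)-5-oxo-2,5-dihydrofuran-2-yl]prop-1-en-2-yl}-4,7-dihydro-1,3,2-dioxasilepin-4-yl]ethaneselenoate | O=C1C=C[C@@H](/C=C(/C)[C@H]2C=C[C@@](C)(CC(=O)[Se]c3ccccc3)O[Si](C(C)(C)C)(C(C)(C)C)O2)O1 | intermediate
24 | (3R,6R,7S,10R)-3α,10α-(di-tert-butylsilanediyldioxy)-8-oxo-13-norgermacra-1(2)Z,4Z-dien-6α,12-olide (H-3β, H-6β, H-7α) | C1C(=O)O[C@@H]2/C=C(/C)[C@H]3C=C[C@@](C)(CC(=O)[C@@H]12)O[Si](C(C)(C)C)(C(C)(C)C)O3 | intermediate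
25 | (3R,6R,7R,8R,10R)-3α,10α-(di-tert-butylsilanediyldioxy)-8β-hydroxy-13-norgermacra-1(2)Z,4Z-dien-6α,12-olide | C1C(=O)O[C@@H]2/C=C(/C)[C@H]3C=C[C@@](C)(C[C@@H](O)[C@@H]12)O[Si](C(C)(C)C)(C(C)(C)C)O3 | intermediate
26 | 3α,10α-(di-tert-butylsilanediyldioxy)-8β-(triethylsilyloxy)-13-norgermacra-1(2)Z,4Z-dien-6α,12-olide | C1C(=O)O[C@@H]2/C=C(/C)[C@H]3C=C[C@@](C)(C[C@@H](O[Si](CC)(CC)CC)[C@@H]12)O[Si](C(C)(C)C)(C(C)(C)C)O3 | intermediate
27 | 13-(dimethylamino)-3α,10α-(di-tert-butylsilanediyldioxy)-8β-(triethylsilyloxy)germacra-1(2)Z,4Z-dien-6α,12-olide (C11 not controlled) | CN(C)CC1C(=O)O[C@@H]2/C=C(/C)[C@H]3C=C[C@@](C)(C[C@@H](O[Si](CC)(CC)CC)[C@@H]12)O[Si](C(C)(C)C)(C(C)(C)C)O3 | intermediate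
28 | 13-(trimethylammonio) analogue of 27, iodide (C11 not controlled) | C[N+](C)(C)CC1C(=O)O[C@@H]2/C=C(/C)[C@H]3C=C[C@@](C)(C[C@@H](O[Si](CC)(CC)CC)[C@@H]12)O[Si](C(C)(C)C)(C(C)(C)C)O3.[I-] | intermediate
29 | 3α,10α-(di-tert-butylsilanediyldioxy)-8β-(triethylsilyloxy)germacra-1(2)Z,4Z,11(13)-trien-6α,12-olide | C=C1C(=O)O[C@@H]2/C=C(/C)[C@H]3C=C[C@@](C)(C[C@@H](O[Si](CC)(CC)CC)[C@@H]12)O[Si](C(C)(C)C)(C(C)(C)C)O3 | intermediate
30 | 3α,8β,10α-trihydroxygermacra-1(2)Z,4Z,11(13)-trien-6α,12-olide | C=C1C(=O)O[C@@H]2/C=C(/C)[C@H](O)/C=C\[C@@](C)(C[C@@H](O)[C@@H]12)O | intermediate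
31 | 8β,10α-dihydroxy-3-oxogermacra-1(2)Z,4Z,11(13)-trien-6α,12-olide | C=C1C(=O)O[C@@H]2/C=C(/C)C(=O)/C=C\[C@@](C)(C[C@@H](O)[C@@H]12)O | intermediate
32 | (3R,6R,7R,8R,10R)-3β,8β-dihydroxy-3α,10α-epoxygermacra-1,4Z,11(13)-trien-6α,12-olide | C=C1C(=O)O[C@@H]2/C=C(/C)[C@@]3(O)C=C[C@@](C)(C[C@@H](O)[C@@H]12)O3 | intermediate
33 | (E)-but-2-enal (crotonaldehyde) | C/C=C/C=O | starting material
34 | (2Z)-2-iodobut-2-enal | C/C=C(\I)C=O | intermediate
35 | (2Z)-2-iodobut-2-en-1-ol | C/C=C(\I)CO | intermediate
36 | (2Z)-2-(hydroxymethyl)but-2-enoic acid | C/C=C(/CO)C(=O)O | intermediate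
37 | (2Z)-2-(acetoxymethyl)but-2-enoic acid | C/C=C(/COC(C)=O)C(=O)O | intermediate
38 | (2Z)-2-(acetoxymethyl)but-2-enoic 2,4,6-trichlorobenzoic anhydride | C/C=C(/COC(C)=O)C(=O)OC(=O)c1c(Cl)cc(Cl)cc1Cl | intermediate
39 | (3R,6R,7R,8R,10R)-8β-[(2Z)-2-(acetoxymethyl)but-2-enoyloxy]-3β-hydroxy-3α,10α-epoxygermacra-1,4Z,11(13)-trien-6α,12-olide (CNP0256971.1) | C=C1C(=O)O[C@@H]2/C=C(/C)[C@@]3(O)C=C[C@@](C)(C[C@@H](OC(=O)/C(=C\C)COC(C)=O)[C@@H]12)O3 | target

## Step count and risks

Total step count: 29. Longest linear sequence: 23 steps (steps 1–5, 8–24 and 29). Steps 6–7 and 25–28 are side branches.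

**Step 18 (key step).** The acyl radical may be reduced to the aldehyde or lose CO before the slow ten-membered closure, because transannular strain makes medium rings the slowest to form. It may also add to C4=C5 or enter cis to the C6–C5 bond. Fallback: a ketyl–olefin cyclisation sets out from aldehyde 21, obtained from 20 with the step 16 oxidant in dry CH2Cl2, where the oxidation stops at the aldehyde. SmI2 with t-BuOH in THF at high dilution should give the C8 ketyl, which adds to C7 of the butenolide. This forms the same C7–C8 bond and delivers the C8 carbinol directly, so the route is rejoined at 25. This fallback makes no new compound (F0). If the carbinol forms as the 8α epimer, the inversion described under step 19 applies.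

**Step 11.** Ring closure of the silyl triflate onto the hindered tertiary C10 hydroxyl may stall, and triflic acid that escapes the base may ionise the doubly allylic C3 carbinol. Fallback: the closure is made in two stages from 13. t-Bu2SiHCl with imidazole in DMF silylates only the secondary C3 hydroxyl to give (3R,4Z,6R,7Z)-1,9-bis(tert-butyldimethylsilyloxy)-6-(di-tert-butylsilyloxy)-3,7-dimethylnona-4,7-dien-3-ol F1. Catalytic KOt-Bu in THF then closes the ring by dehydrogenative Si–O coupling of the Si–H bond with the tertiary alkoxide, which returns to 14.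

**Step 14.** The Z enal may isomerise to the E enal under the Lewis-acidic zinc conditions, and the zinc alkoxide of the free C8 hydroxyl may erode the facial selectivity. Fallback: C6 is set by reduction instead of addition. Enal 16 is treated at −78 °C with the lithium acetylide made from 17 and LiN(i-Pr)2, which adds without isomerisation. This gives methyl (5Z)-6-[(4R,7R)-2,2-di-tert-butyl-4-(2-hydroxyethyl)-4-methyl-4,7-dihydro-1,3,2-dioxasilepin-7-yl]-4-hydroxyhept-5-en-2-ynoate as both C4 epimers F2. MnO2 oxidises the doubly activated carbinol to the 4-oxo-2-ynoate F3. A Midland reduction with (R)-Alpine-Borane (B-isopinocampheyl-9-borabicyclo[3.3.1]nonane), which treats the alkynyl group as the small substituent, returns to 18.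

**Step 19.** Hydride may be delivered to the wrong face of the macrocyclic ketone, whose conformation is not known in advance, or C7 may epimerise before reduction. Fallback: if reduction of 24 gives the 8α-alcohol F4, a Mitsunobu reaction with formic acid, PPh3 and DIAD inverts C8 to the 8β-formate F5. KHCO3 in MeOH at 0 °C cleaves the formate without opening the lactone and returns to 25.

**Step 29.** The side-chain alkene may lose its Z geometry, the allylic acetate may be displaced in the SN2′ sense by amine, and slow acylation of the hindered C8 hydroxyl may leave time for translactonisation. Fallback: the acetate is introduced after the esterification. Iodo alcohol 35 is silylated (TBSCl, imidazole) to (2Z)-tert-butyl[(2-iodobut-2-en-1-yl)oxy]dimethylsilane F6. Exchange with t-BuLi and carboxylation give (2Z)-2-[(tert-butyldimethylsilyloxy)methyl]but-2-enoic acid F7, which has no leaving group. F7 is joined to 32 by a Yamaguchi esterification with catalytic DMAP at low temperature to give the 8-O-acyl silyl ether F8. HF·pyridine gives the hydroxymethyl ester F9, and Ac2O with pyridine acetylates its primary hydroxyl only, which returns to 39.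

## Further compounds

F0 | step 18 | none | none
F1 | step 11 | (3R,4Z,6R,7Z)-1,9-bis(tert-butyldimethylsilyloxy)-6-(di-tert-butylsilyloxy)-3,7-dimethylnona-4,7-dien-3-ol | CC(C)(C)[Si](C)(C)OC/C=C(/C)[C@H](O[SiH](C(C)(C)C)C(C)(C)C)/C=C\[C@@](C)(CCO[Si](C)(C)C(C)(C)C)O
F2 | step 14 | methyl (5Z)-6-[(4R,7R)-2,2-di-tert-butyl-4-(2-hydroxyethyl)-4-methyl-4,7-dihydro-1,3,2-dioxasilepin-7-yl]-4-hydroxyhept-5-en-2-ynoate (both C4 epimers) | COC(=O)C#CC(O)/C=C(/C)[C@H]1C=C[C@@](C)(CCO)O[Si](C(C)(C)C)(C(C)(C)C)O1
F3 | step 14 | methyl (5Z)-6-[(4R,7R)-2,2-di-tert-butyl-4-(2-hydroxyethyl)-4-methyl-4,7-dihydro-1,3,2-dioxasilepin-7-yl]-4-oxohept-5-en-2-ynoate | COC(=O)C#CC(=O)/C=C(/C)[C@H]1C=C[C@@](C)(CCO)O[Si](C(C)(C)C)(C(C)(C)C)O1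
F4 | step 19 | 3α,10α-(di-tert-butylsilanediyldioxy)-8α-hydroxy-13-norgermacra-1(2)Z,4Z-dien-6α,12-olide | C1C(=O)O[C@@H]2/C=C(/C)[C@H]3C=C[C@@](C)(C[C@H](O)[C@@H]12)O[Si](C(C)(C)C)(C(C)(C)C)O3
F5 | step 19 | 3α,10α-(di-tert-butylsilanediyldioxy)-8β-formyloxy-13-norgermacra-1(2)Z,4Z-dien-6α,12-olide | C1C(=O)O[C@@H]2/C=C(/C)[C@H]3C=C[C@@](C)(C[C@@H](OC=O)[C@@H]12)O[Si](C(C)(C)C)(C(C)(C)C)O3
F6 | step 29 | (2Z)-tert-butyl[(2-iodobut-2-en-1-yl)oxy]dimethylsilane | C/C=C(\I)CO[Si](C)(C)C(C)(C)C
F7 | step 29 | (2Z)-2-[(tert-butyldimethylsilyloxy)methyl]but-2-enoic acid | C/C=C(/CO[Si](C)(C)C(C)(C)C)C(=O)O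
F8 | step 29 | 8β-{(2Z)-2-[(tert-butyldimethylsilyloxy)methyl]but-2-enoyloxy}-3β-hydroxy-3α,10α-epoxygermacra-1,4Z,11(13)-trien-6α,12-olide | C=C1C(=O)O[C@@H]2/C=C(/C)[C@@]3(O)C=C[C@@](C)(C[C@@H](OC(=O)/C(=C\C)CO[Si](C)(C)C(C)(C)C)[C@@H]12)O3
F9 | step 29 | 8β-[(2Z)-2-(hydroxymethyl)but-2-enoyloxy]-3β-hydroxy-3α,10α-epoxygermacra-1,4Z,11(13)-trien-6α,12-olide | C=C1C(=O)O[C@@H]2/C=C(/C)[C@@]3(O)C=C[C@@](C)(C[C@@H](OC(=O)/C(=C\C)CO)[C@@H]12)O3
A1 | alternative 1 | ten-membered trimethylsilyl dienol ether (C3 silyl enol ether, 6-O-p-methoxybenzyl, 10-O-triethylsilyl, 2-(tert-butyldimethylsilyloxy)ethyl on C7) | C[Si](C)(C)O/C1=C(/C)C[C@@H](OCc2ccc(OC)cc2)/C(CCO[Si](C)(C)C(C)(C)C)=C/C[C@@](C)(O[Si](CC)(CC)CC)/C=C\1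
A2 | alternative 2 | 8β-(tert-butyldimethylsilyloxy)-3β-hydroxy-3α,10α-epoxygermacra-1,4Z,11(13)-trien-6α,12-olide | C=C1C(=O)O[C@@H]2/C=C(/C)[C@@]3(O)C=C[C@@](C)(C[C@@H](O[Si](C)(C)C(C)(C)C)[C@@H]12)O3
A3 | alternative 3 | 8β-(tert-butyldimethylsilyloxy)-3-hydroxy-10α-(triethylsilyloxy)germacra-4Z,11(13)-dien-1-yn-6α,12-olide | C=C1C(=O)O[C@@H]2/C=C(/C)[C@@H](O)C#C[C@](C)(O[Si](CC)(CC)CC)C[C@@H](O[Si](C)(C)C(C)(C)C)[C@@H]12
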